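## Retrosynthetic overview

1. The target comes from O-demethylation of its methyl ether. The 2-bromophenyl ring comes from a 2-bromo-4-nitrophenyl ring, whose nitro group only activates the C–O coupling and is then erased (NO2 → NH2 → H).
2. The diaryl ether C–O bond comes from SNAr of tetrabromoguaiacol on 2-bromo-1-fluoro-4-nitrobenzene. Tetrabromoguaiacol comes from monomethylation of tetrabromocatechol.
3. Tetrabromocatechol comes from 2,3-dihydroxyterephthalic acid by two C–H brominations and two ipso-bromodecarboxylations; the carboxyl groups are placeholders for Br.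
4. The dihydroxyterephthalate comes from dehydrogenation of diethyl 2,3-dioxocyclohexane-1,4-dicarboxylate. The key C–C bond there is an intermolecular crossed Claisen condensation of diethyl adipate with diethyl oxalate, followed by Dieckmann closure.
5. Ring order: the oxygenated ring is the only ring built (Claisen/Dieckmann, then aromatised). The bromophenyl ring is bought intact and attached afterwards.

Assumption: the target has no stereocentre and no resolvable axis (a tri-ortho-substituted diaryl ether rotates freely), so it is achiral and needs no stereocontrol.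

## Route

Step 1
Reactants: 1 diethyl adipate; 2 diethyl oxalate
Product: 4 diethyl 2,3-dihydroxycyclohexa-1,3-diene-1,4-dicarboxylate (bis-enol tautomer of diethyl 2,3-dioxocyclohexane-1,4-dicarboxylate), via ethoxalyl adipate 3 (not isolated)
Conditions: NaOEt (2.2 equiv), Et2O, 0 °C → reflux, 24 h; then cold 2 M HCl
Reagents that add atoms: none
Why: An intermolecular crossed Claisen condensation of the adipate enolate on the non-enolisable, highly electrophilic oxalate gives 3, whose second α-carbon closes the six-membered ring on the remaining oxalyl ester (Dieckmann condensation); every step is reversible, the sparingly soluble disodium bis-enolate of 4 is the thermodynamic sink, and no stereocentre survives in the planar bis-enol.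

Step 2
Reactants: 4 diethyl 2,3-dihydroxycyclohexa-1,3-diene-1,4-dicarboxylate
Product: 6 diethyl 2,3-dihydroxyterephthalate, via α-bromo keto diester 5 (not isolated)
Conditions: Br2 (1.0 equiv), CHCl3, 0 °C; then reflux until HBr evolution stops
Reagents that add atoms: bromine, BrBr (supplies the Br of 5; none of it remains in 6)
Why: Electrophilic α-bromination of the β-keto ester enol followed by thermal dehydrobromination and tautomerisation (halogenative dehydrogenation) is driven by aromatisation, and any stray ring bromination of 6 is harmless because those positions carry bromine later.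

Step 3
Reactants: 6 diethyl 2,3-dihydroxyterephthalate
Product: 7 2,3-dihydroxyterephthalic acid
Conditions: NaOH (6 equiv), H2O/EtOH, reflux, N2; then conc. HCl to pH 1, filter
Reagents that add atoms: sodium hydroxide, [Na+].[OH-]
Why: Saponification (BAc2) is done at this stage because each ester still has one free ortho position, and nitrogen protects the catecholate from air oxidation.

Step 4
Reactants: 7 2,3-dihydroxyterephthalic acid
Product: 11 3,4,5,6-tetrabromobenzene-1,2-diol (tetrabromocatechol), via monobromo diacid 8 (not isolated), via dibromo diacid 9 (not isolated), via tribromo monoacid 10 (not isolated)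
Conditions: Br2 (5 equiv), AcOH/H2O 4:1, rt → 70 °C; then aq NaHSO3, dilute with water, filter
Reagents that add atoms: bromine, BrBr
Why: Electrophilic aromatic bromination first fills the two free positions, each para to a hydroxyl, and ipso attack ortho to each hydroxyl then expels CO2 (bromodecarboxylation, as in salicylic acid → tribromophenol), while the bisulfite work-up returns any o-quinone to the catechol.

Step 5
Reactants: 11 tetrabromocatechol
Product: 12 2,3,4,5-tetrabromo-6-methoxyphenol (tetrabromoguaiacol)
Conditions: t-BuOK (2.0 equiv), DMF, 0 °C, Ar; MeI (1.0 equiv) added slowly, 0 °C → rt; then 1 M HCl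
Reagents that add atoms: iodomethane, CI
Why: In this Williamson ether synthesis the catecholate dianion (second pKa about 10–11) is far more nucleophilic than the monomethylated phenolate (pKa about 6), so one equivalent of MeI stops at the monoether; neutral diether and unreacted diol are easily separated.

Step 6
Reactants: 12 tetrabromoguaiacol; 13 2-bromo-1-fluoro-4-nitrobenzene
Product: 14 1,2,3,4-tetrabromo-5-(2-bromo-4-nitrophenoxy)-6-methoxybenzene
Conditions: K2CO3 (1.5 equiv), DMSO, 100 °C, 16 h, N2
Reagents that add atoms: none
Why: Nucleophilic aromatic substitution (addition–elimination through a Meisenheimer complex) takes place only at the C–F carbon para to the nitro group, because the C–Br of 13 is meta to it and the bromines of 12 sit on an unactivated ring.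

Step 7
Reactants: 14 1,2,3,4-tetrabromo-5-(2-bromo-4-nitrophenoxy)-6-methoxybenzene
Product: 15 3-bromo-4-(2,3,4,5-tetrabromo-6-methoxyphenoxy)aniline
Conditions: SnCl2·2H2O (4 equiv), conc. HCl, EtOH, 65 °C; then aq NaOH work-up
Reagents that add atoms: none
Why: Tin(II) chloride reduction converts the nitro group to the amine without touching aryl C–Br bonds, which catalytic hydrogenation would endanger.

Step 8
Reactants: 15 3-bromo-4-(2,3,4,5-tetrabromo-6-methoxyphenoxy)aniline
Product: 17 1,2,3,4-tetrabromo-5-(2-bromophenoxy)-6-methoxybenzene, via arenediazonium hydrogen sulfate 16 (not isolated)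
Conditions: NaNO2 in conc. H2SO4, AcOH, 0–5 °C; then 50% aq H3PO2 (15 equiv), 0 °C → rt, 12 h
Reagents that add atoms: sodium nitrite, [Na+].[O-]N=O (second N of 16); sulfuric acid, OS(=O)(=O)O (counter-ion of 16); only hydrogen stays in 17
Why: Diazotisation followed by hydrodediazoniation with hypophosphorous acid (reductive deamination) is clean here because the aryl radical sits para to the ether oxygen, too far from the other ring to cyclise onto it or to abstract from its OMe.

Step 9
Reactants: 17 1,2,3,4-tetrabromo-5-(2-bromophenoxy)-6-methoxybenzene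
Product: 19 2,3,4,5-tetrabromo-6-(2-bromophenoxy)phenol (target), via aryloxydibromoborane 18 (not isolated)
Conditions: BBr3 (2.5 equiv), CH2Cl2, −78 °C → rt, 12 h; then ice/H2O
Reagents that add atoms: boron tribromide, BrB(Br)Br (B and Br of 18 only)
Why: Lewis-acid aryl methyl ether cleavage (bromide attacks the methyl of the BBr3-activated ether) leaves the diaryl ether and all C–Br bonds intact, and hydrolysis of 18 releases the phenol.

## Compound list

1 | diethyl adipate | CCOC(=O)CCCCC(=O)OCC | starting material
2 | diethyl oxalate | CCOC(=O)C(=O)OCC | starting material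
3 | diethyl 2-(2-ethoxy-2-oxoacetyl)hexanedioate (racemic, labile; present as its sodium enolate) | CCOC(=O)C(=O)C(CCCC(=O)OCC)C(=O)OCC | intermediate
4 | diethyl 2,3-dihydroxycyclohexa-1,3-diene-1,4-dicarboxylate | CCOC(=O)C1=C(O)C(O)=C(C(=O)OCC)CC1 | intermediate
5 | diethyl 1-bromo-3-hydroxy-2-oxocyclohex-3-ene-1,4-dicarboxylate (racemic) | CCOC(=O)C1(Br)CCC(C(=O)OCC)=C(O)C1=O | intermediate
6 | diethyl 2,3-dihydroxyterephthalate | CCOC(=O)c1ccc(C(=O)OCC)c(O)c1O | intermediate
7 | 2,3-dihydroxyterephthalic acid | OC(=O)c1ccc(C(O)=O)c(O)c1O | intermediate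
8 | 5-bromo-2,3-dihydroxyterephthalic acid | OC(=O)c1cc(Br)c(C(O)=O)c(O)c1O | intermediate
9 | 2,3-dibromo-5,6-dihydroxyterephthalic acid | OC(=O)c1c(Br)c(Br)c(C(O)=O)c(O)c1O | intermediate
10 | 2,3,4-tribromo-5,6-dihydroxybenzoic acid | OC(=O)c1c(Br)c(Br)c(Br)c(O)c1O | intermediate
11 | 3,4,5,6-tetrabromobenzene-1,2-diol | Oc1c(O)c(Br)c(Br)c(Br)c1Br | intermediate
12 | 2,3,4,5-tetrabromo-6-methoxyphenol | COc1c(O)c(Br)c(Br)c(Br)c1Br | intermediate
13 | 2-bromo-1-fluoro-4-nitrobenzene | Fc1ccc(cc1Br)[N+](=O)[O-] | starting material
14 | 1,2,3,4-tetrabromo-5-(2-bromo-4-nitrophenoxy)-6-methoxybenzene | COc1c(Oc2ccc(cc2Br)[N+](=O)[O-])c(Br)c(Br)c(Br)c1Br | intermediate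
15 | 3-bromo-4-(2,3,4,5-tetrabromo-6-methoxyphenoxy)aniline | COc1c(Oc2ccc(N)cc2Br)c(Br)c(Br)c(Br)c1Br | intermediate
16 | 3-bromo-4-(2,3,4,5-tetrabromo-6-methoxyphenoxy)benzenediazonium hydrogen sulfate | COc1c(Oc2ccc(cc2Br)[N+]#N)c(Br)c(Br)c(Br)c1Br.OS(=O)(=O)[O-] | intermediate
17 | 1,2,3,4-tetrabromo-5-(2-bromophenoxy)-6-methoxybenzene | COc1c(Oc2ccccc2Br)c(Br)c(Br)c(Br)c1Br | intermediate
18 | dibromo[2,3,4,5-tetrabromo-6-(2-bromophenoxy)phenoxy]borane | BrB(Br)Oc1c(Oc2ccccc2Br)c(Br)c(Br)c(Br)c1Br | intermediate
19 | 2,3,4,5-tetrabromo-6-(2-bromophenoxy)phenol (achiral) | Oc1c(Br)c(Br)c(Br)c(Br)c1Oc1ccccc1Br | target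

## Step count

Total step count: 9.
Longest linear sequence: 9 (1/2 → 19).

## Three steps most likely to fail

**Step 1 (crossed Claisen/Dieckmann).** The equilibrium may stall at 3 or lose material to self-cyclisation of 1.

The fallback sets out from 1 and comes back at 4. It replaces the reversible alkoxide chemistry by an irreversible Mukaiyama-type Claisen acylation. Compound 1 is treated with LDA (2.2 equiv) in the presence of TMSCl (in situ quench, THF, −78 °C). Both ester enolates are thereby trapped before they can cyclise, which gives 1,6-diethoxy-1,6-bis(trimethylsilyloxy)hexa-1,5-diene F1.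

F1 and oxalyl chloride (1.0 equiv) are then added slowly and simultaneously to CH2Cl2 (high dilution, −78 °C → rt). C-acylation gives ethyl 2-(2-chloro-2-oxoacetyl)-6-ethoxy-6-(trimethylsilyloxy)hex-5-enoate F2. Its remaining ketene acetal attacks the acid chloride intramolecularly, closes the six-membered ring and gives 4 after tautomerisation.

**Step 4 (double bromodecarboxylation).** Hot aqueous bromine may over-oxidise the catechol to quinone-derived products, or the second carboxyl group may be lost incompletely.

The fallback sets out from 7 and comes back at 11, and it separates decarboxylation from bromination. Compound 7 is heated in quinoline at about 220 °C under N2. Protodecarboxylation proceeds through 2,3-dihydroxybenzoic acid F3 to benzene-1,2-diol (catechol) F4.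

The classical perbromination follows (Br2, 4.2 equiv, AcOH/CHCl3, 0 °C → rt). It runs through 4-bromobenzene-1,2-diol F5, 4,5-dibromobenzene-1,2-diol F6 and 3,4,5-tribromobenzene-1,2-diol F7 to 11.

**Step 6 (SNAr of a weak, doubly ortho-flanked phenolate).** The reaction may be too slow below the temperature at which methyl transfer between phenolates begins.

The fallback sets out from 12 and comes back at 17, bypassing 14–16. It uses metal-free ligand coupling at iodine(III) in place of addition–elimination. 1-Bromo-2-iodobenzene is oxidised with mCPBA and TsOH·H2O (MeCN, 77 °C) to 1-bromo-2-[hydroxy(tosyloxy)-λ3-iodanyl]benzene F8. This is captured in the same pot by 1,3,5-trimethoxybenzene to give (2-bromophenyl)(2,4,6-trimethoxyphenyl)iodonium tosylate F9.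

The potassium salt of 12 (t-BuOK, THF/toluene) is warmed with F9 at 40–60 °C. The electron-rich trimethoxyphenyl group stays on iodine as the spectator, so the 2-bromophenyl group is transferred to oxygen and 17 forms directly.

## Further compounds

F1 | step 1 | 1,6-diethoxy-1,6-bis(trimethylsilyloxy)hexa-1,5-diene (E/Z mixture) | CCOC(O[Si](C)(C)C)=CCCC=C(OCC)O[Si](C)(C)C
F2 | step 1 | ethyl 2-(2-chloro-2-oxoacetyl)-6-ethoxy-6-(trimethylsilyloxy)hex-5-enoate (racemic, E/Z mixture) | CCOC(=O)C(CCC=C(OCC)O[Si](C)(C)C)C(=O)C(=O)Cl
F3 | step 4 | 2,3-dihydroxybenzoic acid | OC(=O)c1cccc(O)c1O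
F4 | step 4 | benzene-1,2-diol (catechol) | Oc1ccccc1O
F5 | step 4 | 4-bromobenzene-1,2-diol | Oc1ccc(Br)cc1O
F6 | step 4 | 4,5-dibromobenzene-1,2-diol | Oc1cc(Br)c(Br)cc1O
F7 | step 4 | 3,4,5-tribromobenzene-1,2-diol | Oc1cc(Br)c(Br)c(Br)c1O
F8 | step 6 | 1-bromo-2-[hydroxy(tosyloxy)-λ3-iodanyl]benzene | OI(OS(=O)(=O)c1ccc(C)cc1)c1ccccc1Br
F9 | step 6 | (2-bromophenyl)(2,4,6-trimethoxyphenyl)iodonium tosylate | COc1cc(OC)c([I+]c2ccccc2Br)c(OC)c1.Cc1ccc(cc1)S(=O)(=O)[O-]
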